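**Plan**
- Ring A is numbered C1 (bears the hexanoyl group), C2, C3 (quaternary: methyl and prenyl), C4, C5 (bears the arylmethyl group), C6; ring B is the aromatic ring.
- Enabling feature: the hexanoyl carbonyl carbon, C1, C6, C5, C4, C3 and C2 of ring A form a cyclised 3,5,7-triketo ester (C2 is the former ester carbon), and a 2,3,6-trisubstituted 4-pyranone stores exactly this chain.
- Retrosynthesis: remove the two MOM ethers of ring B; cut C1–C2 of ring A back to the pyranone; cut the pyranone into hexanoylketene and a silyl enol ether; cut the enol ether, through an enone, into a ring B aldehyde and a chiral methyl ketone.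
- Forward: ring B aldehyde from phloroglucinol; aldol condensation; 1,4-hydrosilylation; acylketene cycloaddition closes the pyranone; hydroxide opens it and a Dieckmann step closes ring A; deprotection.
- Stereochemistry: the only stereocentre, C3 (R), is set in step 1 by phase-transfer prenylation; it carries no hydrogen and is not touched again.

Key step: step 11

Assumption 1: the cinchonidine-derived catalyst of step 1 is taken to give the R ester; if a test run shows the opposite sense, the pseudoenantiomeric cinchonine-derived salt is used in the same way.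
Assumption 2: ring A is written as the 3,5-dihydroxycyclohexa-2,5-dienone tautomer of the given SMILES, and the descriptor 4R refers to that tautomer.

**Route**

Step 1
Reactants: 1 methyl 2-methylacetoacetate; 2 prenyl bromide
Product: 3 methyl (2R)-2-acetyl-2,5-dimethylhex-4-enoate
Conditions: O-allyl-N-(9-anthracenylmethyl)cinchonidinium bromide (10 mol %), K2CO3 (powdered), toluene, −20 → 0 °C
Reagents that add atoms: none
Why: Asymmetric phase-transfer alkylation of an α-substituted β-keto ester: the chiral ammonium cation pairs tightly with the enolate of 1 and shields one face, so prenyl bromide should attack carbon from the other face (SN2) and set the R quaternary centre, while the mild carbonate base spares the methyl ester and the non-enolisable product from retro-Claisen cleavage.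

Step 2
Reactants: 4 phloroglucinol; 5 butanoyl chloride
Product: 6 1-(2,4,6-trihydroxyphenyl)butan-1-one
Conditions: AlCl3 (3.5 equiv), PhNO2–CH2Cl2, 0 → 50 °C; ice/aq HCl
Reagents that add atoms: none
Why: Friedel–Crafts acylation of the very electron-rich phloroglucinol, which should stop after one acyl group because the chelated ketone deactivates the ring.

Step 3
Reactants: 6 1-(2,4,6-trihydroxyphenyl)butan-1-one
Product: 7 1-(2,6-dihydroxy-4-methoxyphenyl)butan-1-one
Conditions: Me2SO4 (1.0 equiv), K2CO3 (1.1 equiv), acetone, rt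
Reagents that add atoms: dimethyl sulfate, COS(=O)(=O)OC
Why: Williamson O-methylation that should select the 4-hydroxyl, the only phenol not hydrogen-bonded to the ketone and the most acidic one, when one equivalent of the methylating agent and a weak base are used.

Step 4
Reactants: 7 1-(2,6-dihydroxy-4-methoxyphenyl)butan-1-one
Product: 9 3-butanoyl-2,4-dihydroxy-6-methoxybenzaldehyde, via α-chloro ether 8 (not isolated)
Conditions: Cl2CHOMe (1.3 equiv), TiCl4 (3 equiv), CH2Cl2, −10 → 0 °C; then ice-water
Reagents that add atoms: dichloromethyl methyl ether, COC(Cl)Cl; water, O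
Why: Rieche formylation (electrophilic aromatic substitution) as applied to acylphloroglucinols; the two free ring positions of 7 are equivalent, so one aldehyde should result after hydrolysis of the chloro ether, and the first formyl group deactivates the ring against a second.

Step 5
Reactants: 9 3-butanoyl-2,4-dihydroxy-6-methoxybenzaldehyde
Product: 11 3-butanoyl-6-methoxy-2,4-bis(methoxymethoxy)benzaldehyde, via disodium bisphenoxide 10 (not isolated)
Conditions: NaH (2.4 equiv), DMF, 0 °C; then MOMCl (2.6 equiv), 0 °C → rt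
Reagents that add atoms: chloromethyl methyl ether, COCCl
Why: Williamson etherification of the bisphenoxide; NaH is chosen because both hydroxyls are chelated to carbonyl groups, and MOM ethers should withstand all later bases, the hydrosilylation and the thermolysis yet leave under mild acid.

Step 6
Reactants: 3 methyl (2R)-2-acetyl-2,5-dimethylhex-4-enoate; 11 3-butanoyl-6-methoxy-2,4-bis(methoxymethoxy)benzaldehyde
Product: 13 methyl (2R)-2-{3-[3-butanoyl-6-methoxy-2,4-bis(methoxymethoxy)phenyl]-3-hydroxypropanoyl}-2,5-dimethylhex-4-enoate (both carbinol epimers), via lithium enolate 12 (not isolated)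
Conditions: LiN(i-Pr)2 (1.05 equiv), THF, −78 °C; then 11, −78 °C; AcOH quench at −78 °C
Reagents that add atoms: none
Why: Directed aldol addition: 3 has α-hydrogens only on the acetyl methyl group, so one kinetic enolate forms and should add to the non-enolisable aldehyde at −78 °C far faster than it exchanges protons with the hindered aryl ketone; the new carbinol centre is removed in the next step and is not controlled.

Step 7
Reactants: 13 methyl (2R)-2-{3-[3-butanoyl-6-methoxy-2,4-bis(methoxymethoxy)phenyl]-3-hydroxypropanoyl}-2,5-dimethylhex-4-enoate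
Product: 15 methyl (2R)-2-{(2E)-3-[3-butanoyl-6-methoxy-2,4-bis(methoxymethoxy)phenyl]prop-2-enoyl}-2,5-dimethylhex-4-enoate, via benzylic mesylate 14 (not isolated)
Conditions: MsCl, Et3N, CH2Cl2, 0 °C; then DBU, 0 °C → rt
Reagents that add atoms: none
Why: Mesylation followed by base-induced elimination (E1cB, helped by the electron-rich aryl group) should give the conjugated enone in its thermodynamically preferred E geometry without acid that would endanger the MOM ethers.

Step 8
Reactants: 15 methyl (2R)-2-{(2E)-3-[3-butanoyl-6-methoxy-2,4-bis(methoxymethoxy)phenyl]prop-2-enoyl}-2,5-dimethylhex-4-enoate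
Product: 16 methyl (2R)-2-{(1Z)-3-[3-butanoyl-6-methoxy-2,4-bis(methoxymethoxy)phenyl]-1-[(triethylsilyl)oxy]prop-1-en-1-yl}-2,5-dimethylhex-4-enoate
Conditions: Et3SiH (1.5 equiv), RhCl(PPh3)3 (2 mol %), toluene, 50 °C
Reagents that add atoms: triethylsilane, CC[SiH](CC)CC
Why: Rhodium-catalysed 1,4-hydrosilylation of an enone with a trialkylsilane gives the silyl enol ether regiospecifically and without base, so the butanoyl ketone of ring B, the ester and the trisubstituted alkene should stay untouched; the s-cis enone is expected to give mainly the Z enol ether, and either geometry serves the next step.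

Step 9
Reactants: 17 2,2,6-trimethyl-4H-1,3-dioxin-4-one; 18 1-iodobutane
Product: 20 2,2-dimethyl-6-pentyl-4H-1,3-dioxin-4-one, via lithium dienolate 19 (not isolated)
Conditions: LiN(i-Pr)2 (1.1 equiv), THF, −78 °C; DMPU; then 18, −78 → −30 °C
Reagents that add atoms: none
Why: γ-Alkylation of the extended lithium dienolate of the dioxinone with a primary iodide (SN2), a standard way to lengthen the 6-substituent of an acylketene precursor.

Step 10
Reactants: 16 methyl (2R)-2-{(1Z)-3-[3-butanoyl-6-methoxy-2,4-bis(methoxymethoxy)phenyl]-1-[(triethylsilyl)oxy]prop-1-en-1-yl}-2,5-dimethylhex-4-enoate; 20 2,2-dimethyl-6-pentyl-4H-1,3-dioxin-4-one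
Product: 23 methyl (2R)-2-{3-[(3-butanoyl-6-methoxy-2,4-bis(methoxymethoxy)phenyl)methyl]-4-oxo-6-pentyl-4H-pyran-2-yl}-2,5-dimethylhex-4-enoate, via hexanoylketene 21 (not isolated), via silyloxy-dihydropyranone cycloadduct 22 (not isolated)
Conditions: 20 (3 equiv, slow addition), toluene, 110 °C; then CSA (10 mol %), CH2Cl2, rt
Reagents that add atoms: none
Why: Retro-[4+2] loss of acetone from 20 frees hexanoylketene, which the electron-rich enol ether should capture in a hetero-[4+2] cycloaddition (ketene carbon to the CH terminus, acyl oxygen to the silyloxy carbon, as the polarity of both partners dictates), and acid-catalysed loss of triethylsilanol from the adduct then gives the 4-pyranone.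

Step 11
Reactants: 23 methyl (2R)-2-{3-[(3-butanoyl-6-methoxy-2,4-bis(methoxymethoxy)phenyl)methyl]-4-oxo-6-pentyl-4H-pyran-2-yl}-2,5-dimethylhex-4-enoate
Product: 25 (4R)-6-{[3-butanoyl-6-methoxy-2,4-bis(methoxymethoxy)phenyl]methyl}-2-hexanoyl-3,5-dihydroxy-4-methyl-4-(3-methylbut-2-en-1-yl)cyclohexa-2,5-dien-1-one, via triketo ester enolate 24 (not isolated)
Conditions: KOH (8 equiv), MeOH–H2O (10:1), rt → 45 °C; then 1 M HCl to pH 4, 0 °C
Reagents that add atoms: potassium hydroxide, [K+].[OH-]
Why: Hydroxide adds in conjugate fashion to the pentyl-bearing ring carbon of the pyranone, which is far less hindered than the carbon next to the quaternary centre, and the ring opens to the enolate of triketo ester 24, the hydroxide oxygen ending as the hexanoyl carbonyl oxygen. The doubly activated carbon between the hexanoyl and the central carbonyl group then attacks the methyl ester and expels methoxide, a Dieckmann (intramolecular Claisen) condensation that forms the C1–C2 bond and closes ring A in the 6-exo-trig mode. The closest known chemistry is the alkaline opening of 2,6-disubstituted 4-pyranones to 1,3,5-triketones and the Claisen cyclisation of 3,5,7-triketo esters to acylphloroglucinols. No stereocentre is formed; C3 is quaternary, has no α-hydrogen and cannot epimerise, and the same lack of hydrogen excludes the resorcylate-type aldol closure, so the only aldol left would need the pentyl α-carbon, which hydroxide does not deprotonate, to attack a ketone shielded by the quaternary carbon. The step needs C-acylation to outrun saponification of the ester, which is favoured because the α-quaternary ester is hindered toward external hydroxide but held next to the internal carbanion, and the fully delocalised triketone enolate of 25 is the thermodynamic sink. Ring B carries no free phenol, so the methylene bridge should not fragment in base.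

Step 12
Reactants: 25 (4R)-6-{[3-butanoyl-6-methoxy-2,4-bis(methoxymethoxy)phenyl]methyl}-2-hexanoyl-3,5-dihydroxy-4-methyl-4-(3-methylbut-2-en-1-yl)cyclohexa-2,5-dien-1-one
Product: 26 (4R)-6-[(3-butanoyl-2,4-dihydroxy-6-methoxyphenyl)methyl]-2-hexanoyl-3,5-dihydroxy-4-methyl-4-(3-methylbut-2-en-1-yl)cyclohexa-2,5-dien-1-one (CNP0219674.1)
Conditions: HCl (3 M in MeOH), rt
Reagents that add atoms: none
Why: Acid-catalysed acetal exchange with methanol should remove both MOM ethers, which are activated by the neighbouring aryl ketone, under conditions mild enough to spare the prenyl alkene, the methylene bridge and the aryl methyl ether.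

**Compound list**
1 | methyl 2-methylacetoacetate (racemic) | CC(=O)C(C)C(=O)OC | starting material
2 | prenyl bromide (1-bromo-3-methylbut-2-ene) | CC(C)=CCBr | starting material
3 | methyl (2R)-2-acetyl-2,5-dimethylhex-4-enoate | CC(=O)[C@@](C)(CC=C(C)C)C(=O)OC | intermediate
4 | phloroglucinol | Oc1cc(O)cc(O)c1 | starting material
5 | butanoyl chloride | CCCC(Cl)=O | starting material
6 | 1-(2,4,6-trihydroxyphenyl)butan-1-one | CCCC(=O)c1c(O)cc(O)cc1O | intermediate
7 | 1-(2,6-dihydroxy-4-methoxyphenyl)butan-1-one | CCCC(=O)c1c(O)cc(OC)cc1O | intermediate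
8 | 1-{3-[chloro(methoxy)methyl]-2,6-dihydroxy-4-methoxyphenyl}butan-1-one, formed in the flask | CCCC(=O)c1c(O)cc(OC)c(C(Cl)OC)c1O | intermediate
9 | 3-butanoyl-2,4-dihydroxy-6-methoxybenzaldehyde | CCCC(=O)c1c(O)cc(OC)c(C=O)c1O | intermediate
10 | disodium 3-butanoyl-2-formyl-5-methoxybenzene-1,3-diolate (bisphenoxide of 9), formed in the flask | CCCC(=O)c1c([O-])cc(OC)c(C=O)c1[O-].[Na+].[Na+] | intermediate
11 | 3-butanoyl-6-methoxy-2,4-bis(methoxymethoxy)benzaldehyde | CCCC(=O)c1c(OCOC)cc(OC)c(C=O)c1OCOC | intermediate
12 | lithium (3R)-3-(methoxycarbonyl)-3,6-dimethylhepta-1,5-dien-2-olate (enolate of 3), formed in the flask | [Li]OC(=C)[C@@](C)(CC=C(C)C)C(=O)OC | intermediate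
13 | methyl (2R)-2-{3-[3-butanoyl-6-methoxy-2,4-bis(methoxymethoxy)phenyl]-3-hydroxypropanoyl}-2,5-dimethylhex-4-enoate, both carbinol epimers | CCCC(=O)c1c(OCOC)cc(OC)c(C(O)CC(=O)[C@@](C)(CC=C(C)C)C(=O)OC)c1OCOC | intermediate
14 | methanesulfonate of 13, both epimers, formed in the flask | CCCC(=O)c1c(OCOC)cc(OC)c(C(OS(C)(=O)=O)CC(=O)[C@@](C)(CC=C(C)C)C(=O)OC)c1OCOC | intermediate
15 | methyl (2R)-2-{(2E)-3-[3-butanoyl-6-methoxy-2,4-bis(methoxymethoxy)phenyl]prop-2-enoyl}-2,5-dimethylhex-4-enoate | CCCC(=O)c1c(OCOC)cc(OC)c(/C=C/C(=O)[C@@](C)(CC=C(C)C)C(=O)OC)c1OCOC | intermediate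
16 | methyl (2R)-2-{(1Z)-3-[3-butanoyl-6-methoxy-2,4-bis(methoxymethoxy)phenyl]-1-[(triethylsilyl)oxy]prop-1-en-1-yl}-2,5-dimethylhex-4-enoate | CC[Si](CC)(CC)O/C(=C\Cc1c(OC)cc(OCOC)c(C(=O)CCC)c1OCOC)[C@@](C)(CC=C(C)C)C(=O)OC | intermediate
17 | 2,2,6-trimethyl-4H-1,3-dioxin-4-one | CC1=CC(=O)OC(C)(C)O1 | starting material
18 | 1-iodobutane | CCCCI | starting material
19 | lithium 2,2-dimethyl-6-methylidene-6H-1,3-dioxin-4-olate (dienolate of 17), formed in the flask | C=C1C=C(O[Li])OC(C)(C)O1 | intermediate
20 | 2,2-dimethyl-6-pentyl-4H-1,3-dioxin-4-one | CCCCCC1=CC(=O)OC(C)(C)O1 | intermediate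
21 | hexanoylketene (3-oxooct-1-en-1-one), formed in the flask | CCCCCC(=O)C=C=O | intermediate
22 | methyl (2R)-2-{3-[(3-butanoyl-6-methoxy-2,4-bis(methoxymethoxy)phenyl)methyl]-4-oxo-6-pentyl-2-[(triethylsilyl)oxy]-3,4-dihydro-2H-pyran-2-yl}-2,5-dimethylhex-4-enoate, ring stereocentres not defined, formed in the flask | CCCCCC1=CC(=O)C(Cc2c(OC)cc(OCOC)c(C(=O)CCC)c2OCOC)C(O[Si](CC)(CC)CC)(O1)[C@@](C)(CC=C(C)C)C(=O)OC | intermediate
23 | methyl (2R)-2-{3-[(3-butanoyl-6-methoxy-2,4-bis(methoxymethoxy)phenyl)methyl]-4-oxo-6-pentyl-4H-pyran-2-yl}-2,5-dimethylhex-4-enoate | CCCCCc1cc(=O)c(Cc2c(OC)cc(OCOC)c(C(=O)CCC)c2OCOC)c(o1)[C@@](C)(CC=C(C)C)C(=O)OC | intermediate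
24 | methyl (2R)-2-{2-[(3-butanoyl-6-methoxy-2,4-bis(methoxymethoxy)phenyl)methyl]-3,5-dioxodecanoyl}-2,5-dimethylhex-4-enoate, present as its potassium enolate in the flask | CCCCCC(=O)CC(=O)C(Cc1c(OC)cc(OCOC)c(C(=O)CCC)c1OCOC)C(=O)[C@@](C)(CC=C(C)C)C(=O)OC | intermediate
25 | (4R)-6-{[3-butanoyl-6-methoxy-2,4-bis(methoxymethoxy)phenyl]methyl}-2-hexanoyl-3,5-dihydroxy-4-methyl-4-(3-methylbut-2-en-1-yl)cyclohexa-2,5-dien-1-one | CCCCCC(=O)C1=C(O)[C@](C)(CC=C(C)C)C(O)=C(Cc2c(OC)cc(OCOC)c(C(=O)CCC)c2OCOC)C1=O | intermediate
26 | (4R)-6-[(3-butanoyl-2,4-dihydroxy-6-methoxyphenyl)methyl]-2-hexanoyl-3,5-dihydroxy-4-methyl-4-(3-methylbut-2-en-1-yl)cyclohexa-2,5-dien-1-one | CCCCCC(=O)C1=C(O)[C@](C)(CC=C(C)C)C(O)=C(Cc2c(OC)cc(O)c(C(=O)CCC)c2O)C1=O | target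

**Count**
Total steps: 12. Longest linear sequence: 10 steps (steps 2, 3, 4, 5, 6, 7, 8, 10, 11, 12, from phloroglucinol).

**Steps most likely to fail**

Step 10. The acylketene may dimerise faster than the hindered trisubstituted enol ether captures it, and the silyl group may be lost by protonolysis during the long heating. The fallback sets out from 16 and returns at 23. A Mukaiyama aldol addition of 16 to oct-2-ynal (BF3·OEt2, CH2Cl2, −78 °C) should give the β-hydroxy ynone methyl (2R)-2-{2-[(3-butanoyl-6-methoxy-2,4-bis(methoxymethoxy)phenyl)methyl]-3-hydroxydec-4-ynoyl}-2,5-dimethylhex-4-enoate F3. Dess–Martin oxidation (NaHCO3, CH2Cl2) should then give the ynedione methyl (2R)-2-{2-[(3-butanoyl-6-methoxy-2,4-bis(methoxymethoxy)phenyl)methyl]-3-oxodec-4-ynoyl}-2,5-dimethylhex-4-enoate F4. Its enol oxygen is expected to add 6-endo-dig to the alkyne under Ph3PAuCl/AgOTf (5 mol %, toluene, rt) to give pyranone 23.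

Step 11. Ring opening of the hindered pyranone may be slow, so that external hydroxide saponifies the ester before the Claisen closure can take place. The fallback sets out from 16 and 20 and returns at 25 without hydroxide and without the pyranone. The thermolysis of step 10 is run without the acid treatment, and cycloadduct 22 is desilylated with Bu4NF/AcOH (THF, 0 °C). This should give the cyclic hemiketal methyl (2R)-2-{3-[(3-butanoyl-6-methoxy-2,4-bis(methoxymethoxy)phenyl)methyl]-2-hydroxy-4-oxo-6-pentyl-3,4-dihydro-2H-pyran-2-yl}-2,5-dimethylhex-4-enoate F5, the ring tautomer of triketo ester 24. NaOMe in dry MeOH (0 °C → rt) should open F5 to the enolate of 24 and drive the same Claisen closure to 25.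

Step 1. The geometry of the acyclic enolate is not fixed, so facial discrimination in the ion pair may be poor and the enantiomeric purity of 3 too low. The fallback sets out from 1 and returns at 3 by a chiral-auxiliary alkylation. Condensation of 1 with L-valine tert-butyl ester (catalytic acid, azeotropic removal of water) should give the enamino ester methyl (2Z)-3-{[(2S)-1-tert-butoxy-3-methyl-1-oxobutan-2-yl]amino}-2-methylbut-2-enoate F1. Lithiation with LiN(i-Pr)2 and alkylation with 2 at −78 °C should give the imine methyl (2R)-2-{N-[(2S)-1-tert-butoxy-3-methyl-1-oxobutan-2-yl]ethanimidoyl}-2,5-dimethylhex-4-enoate F2. The alkylation is run in toluene containing HMPA or in THF; the two media are expected to give opposite senses of induction, and the one that leads to R is used. Cold dilute aqueous acid should hydrolyse F2 to 3, and the amino ester is recovered.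

**Further compounds**
F1 | step 1 | methyl (2Z)-3-{[(2S)-1-tert-butoxy-3-methyl-1-oxobutan-2-yl]amino}-2-methylbut-2-enoate | COC(=O)/C(C)=C(C)\N[C@@H](C(C)C)C(=O)OC(C)(C)C
F2 | step 1 | methyl (2R)-2-{N-[(2S)-1-tert-butoxy-3-methyl-1-oxobutan-2-yl]ethanimidoyl}-2,5-dimethylhex-4-enoate | CC(=N[C@@H](C(C)C)C(=O)OC(C)(C)C)[C@@](C)(CC=C(C)C)C(=O)OC
F3 | step 10 | methyl (2R)-2-{2-[(3-butanoyl-6-methoxy-2,4-bis(methoxymethoxy)phenyl)methyl]-3-hydroxydec-4-ynoyl}-2,5-dimethylhex-4-enoate | CCCCCC#CC(O)C(Cc1c(OC)cc(OCOC)c(C(=O)CCC)c1OCOC)C(=O)[C@@](C)(CC=C(C)C)C(=O)OC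
F4 | step 10 | methyl (2R)-2-{2-[(3-butanoyl-6-methoxy-2,4-bis(methoxymethoxy)phenyl)methyl]-3-oxodec-4-ynoyl}-2,5-dimethylhex-4-enoate | CCCCCC#CC(=O)C(Cc1c(OC)cc(OCOC)c(C(=O)CCC)c1OCOC)C(=O)[C@@](C)(CC=C(C)C)C(=O)OC
F5 | step 11 | methyl (2R)-2-{3-[(3-butanoyl-6-methoxy-2,4-bis(methoxymethoxy)phenyl)methyl]-2-hydroxy-4-oxo-6-pentyl-3,4-dihydro-2H-pyran-2-yl}-2,5-dimethylhex-4-enoate | CCCCCC1=CC(=O)C(Cc2c(OC)cc(OCOC)c(C(=O)CCC)c2OCOC)C(O)(O1)[C@@](C)(CC=C(C)C)C(=O)OC
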